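**Burst ceiling.** You asked for a quick number on the flask, so I started from one ratio, [nucleophile] over twice [electrophile] as charged, which gave 75.3%. I called it the burst ceiling: the part of the electrophile that can react if the proton from each turn settles at once on a second nucleophile, so that every turn costs two. Protonated nucleophile would then be the nucleophile's resting state.

| flask | electrophile | nucleophile | free base | remark | time |
|---|---|---|---|---|---|
| Monday's | 0.095 M | 0.143 M | 0.20 M | run made earlier |  |
| Sunday's | 0.095 M | 0.143 M | 0.31 M | run made earlier |  |
| flask | 0.095 M | 0.143 M | 0.143 M |  | 5.0 min |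

| run | time / min | electrophile / % | target / % |
|---|---|---|---|
| Monday's | 0.500 | 25.4 | 69.3 |
| Monday's | 1.00 | 14.8 | 73.0 |
| Monday's | 1.50 | 13.2 | 75.6 |
| Monday's | 2.00 | 12.2 | 80.5 |
| Monday's | 2.50 | 9.0 | 80.3 |
| Monday's | 3.00 | 6.0 | 84.6 |
| Sunday's | 0.500 | 25.0 | 69.7 |
| Sunday's | 1.00 | 18.8 | 74.6 |
| Sunday's | 1.50 | 13.6 | 76.3 |
| Sunday's | 2.00 | 10.5 | 80.1 |
| Sunday's | 2.50 | 10.5 | 84.6 |
| Sunday's | 3.00 | 4.9 | 84.1 |

(readings scatter by 1 percentage point)

- part of the electrophile that has reacted at 5.0 min
- share of the unused nucleophile that is free and not bound as protonated nucleophile, at 5.0 min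

- what was read earlier has a scatter of 1 percentage point, one standard deviation
- the earlier runs do not show how much of nucleophile is bound; that part of a forecast is a guess

**Reading it.** Both runs bent there, with 74.6% and 75.0% of the electrophile used at 0.500 min. I took loss of electrophile to follow free [nucleophile]. Monday's readings gave 2.74 min⁻¹ over the burst and 0.577 min⁻¹ after it. As a rough stand-in for mean free [nucleophile] over the burst I took the midpoint of a straight fall from its charge to zero, 0.0715 M, and the same amount stays unused at the ceiling. The flask has Monday's charges of both, so tail over burst, 21.1%, was my rough estimate of fr, on the high side if the fall curved steeply at first.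

**The forecast.** It stood at 96% reacted and 80% free, on the ground that “The lack of base dependence leans towards the stronger base”. On fr it differed from my estimate.

**The result.** The flask gave 96.3% reacted and 11.3% free.

    electrophile + nucleophile → acid set free + target (k = 1.00 L mol⁻¹ s⁻¹)
    nucleophile + acid set free ⇌ protonated nucleophile, settled at all times (K = 16000 L mol⁻¹)
    acid set free + free base ⇌ salt of the base (K = 81000 L mol⁻¹, k = 1.10 L mol⁻¹ s⁻¹)
    2 electrophile → self-condensation product (k = 0.0550 L mol⁻¹ s⁻¹)
    acid set free → by-product carried off (k = 0.00500 s⁻¹)

**Ceiling kept.** At 0.500 min the flask's target stood at 68.6%, under the ceiling of 75.3%. In the flask, electrophile's half-life by its step with nucleophile was 0.19 min at 0.104 min, far shorter than free base's 21 min by the forward step with acid set free alone at 5.00 min. At that later time protonated nucleophile stood at 0.0544 M, more than the 0.0259 M of salt of the base. A second flask with 0.057 M of electrophile has a ceiling of 125%, above its whole charge, and it gave >99.9% reacted with 41.8% free.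

The earlier runs and the new flask were generated by integration from invented constants, and the scatter is random.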